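Over 40 h in a closed, stirred flask at constant temperature, I had to say how much product each of three charges of substrate gives.

| flask | substrate | remark | time |
|---|---|---|---|
| winter | 2.8 mM | run made earlier |  |
| midnight | 24 mM | run made earlier |  |
| alpha | 2.0 mM |  | 40 h |
| epsilon | 6.0 mM |  | 40 h |
| theta | 20 mM |  | 40 h |

| run | time / h | product / % | substrate / % |
|---|---|---|---|
| winter | 6.00 | 0 | 101 |
| winter | 12.0 | 0 | 98 |
| winter | 15.0 | 1 | 100 |
| winter | 25.0 | 1 | 97 |
| winter | 30.0 | 4 | 101 |
| winter | 40.0 | 5 | 98 |
| midnight | 6.00 | 2 | 100 |
| midnight | 12.0 | 4 | 94 |
| midnight | 15.0 | 14 | 89 |
| midnight | 25.0 | 76 | 24 |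
| midnight | 30.0 | 92 | 7 |
| midnight | 40.0 | 100 | 2 |

(standard deviation of a reading: 1.5 percentage points)

- [product] at the end for alpha, epsilon, theta, in this order
- how that number moves from the first to the last of them (falls, then rises / hardly changes / rises, then falls / falls all the way / rises all the way)

- "hardly changes" means that all values lie within two and a half points (for a concentration: within two and a half percent of the largest)

The two earlier runs did not seem to go together. Midnight was charged about ten times as strong as winter, yet at 40.0 h it showed 100% product against winter's 5%, whereas a plain first-order flask turns the same percentage at any charge. Midnight crept and then surged, which I read as autocatalysis: product helps to make more product. In such a flask, while product does the turning, the ratio of product to substrate grows exponentially, faster at a stronger charge. Between 15.0 h and 25.0 h in midnight, the natural logarithm of that ratio rose by 3.00.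

So I defined the growth dose D, the charge multiplied by the hours that raise the ratio by a factor e, and read it as 288 M·s. D divided by the charge is a flask's growth time, so 40 h held 1.00 growth times for alpha, 3.00 for epsilon and 10.0 for theta.

I took the first product to come from a slow direct step, a small seed that I treated as a correction. Early on, the percentage formed goes with the growth time multiplied by e raised to the count, less one. Scaling winter's 5%, good to 1.5 percentage points, I reckoned about 0.0787 mM for alpha.

The forecast, reading “slow direct conversion plus autocatalysis”, gave 0.08 mM, 0.8 mM and 19.6 mM, with the shape rises all the way.

The flask gave 0.0566 mM, 0.620 mM and 19.6 mM, with the shape rises all the way, so the forecast stood higher than the flask at alpha and level with it at theta.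

    substrate + product → 2 product (k = 13.0 M⁻¹ h⁻¹)
    substrate → product (k = 4.10 × 10⁻⁴ h⁻¹)

From 20.0 h to 40.0 h, D counted 5.00 growth times for theta, and the logarithm of theta's ratio rose by 5.21. For alpha, D gave a growth time of 40.0 h, so the 40 h allowed held about one. Set beside a tenfold time, the time allowed told on alpha: alpha stood at 0.0566 mM, while ten times the time gave 2.00 mM, which is 99.8% of its charge.

The earlier runs and the new flask were generated by integration with made-up constants, and the scatter is random.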